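**Retrosynthetic overview**

- Target 9 is (2S)-5,7,8,3',4'-pentamethoxyflavanone. Rings A and B are bought as arenes; ring C (the pyranone) is the only ring made and is closed last.
- Enabling feature: in ring C the ketone carbon C4 sits on ring A ortho to the ring oxygen O1, C3 is an unsubstituted CH2, and C2 carries O1, ring B and one H. Ring C is therefore the formal adduct of an aldehyde C4–H across an O1–C2(aryl)=C3H2 enol ether, and 9 is an isomer of the achiral aldehyde 8.
- Key disconnection C3–C4: enantioselective intramolecular hydroacylation of 8 closes ring C, creates the ketone and sets C2 in one atom-economic operation.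
- 8 comes from bromo ether 7 by E2 loss of HBr; 7 comes from phenol 4 and bromohydrin 6 by Mitsunobu etherification.
- 4 comes from 1,2,3,5-tetramethoxybenzene 1 (formylation, then chelation-controlled mono-demethylation); 6 comes from bromoketone 5.

Key step: step 6

Assumption: the absolute sense of induction in step 6 cannot be predicted with certainty for an oxygen-tethered alkene; both enantiomers of the ligand are commercially available, and one is to be chosen by a test run so that the (2S)-flavanone is formed.

**Route**

Step 1
Reactants: 1 1,2,3,5-tetramethoxybenzene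
Product: 3 2,3,4,6-tetramethoxybenzaldehyde, via aryl iminium chloride 2 (not isolated)
Conditions: POCl3, DMF, 0 °C → 60 °C; then H2O, rt
Reagents that add atoms: N,N-dimethylformamide, CN(C)C=O; water, O
Why: Vilsmeier–Haack formylation, in which the chloroiminium ion attacks one of the two free ring positions of the highly activated arene (they are equivalent by symmetry) and iminium salt 2 is hydrolysed on aqueous work-up.

Step 2
Reactants: 3 2,3,4,6-tetramethoxybenzaldehyde
Product: 4 2-hydroxy-3,4,6-trimethoxybenzaldehyde
Conditions: BCl3 (1.2 equiv), CH2Cl2, −78 °C → 0 °C; then H2O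
Reagents that add atoms: none
Why: Chelation-controlled Lewis acid ether cleavage, in which BCl3 binds the carbonyl oxygen and cleaves an ortho methoxy group; the 2-methoxy group, flanked by CHO and the 3-methoxy group and twisted out of the ring plane, is the more basic of the two and should be the one lost.

Step 3
Reactants: 5 2-bromo-1-(3,4-dimethoxyphenyl)ethan-1-one
Product: 6 rac-2-bromo-1-(3,4-dimethoxyphenyl)ethan-1-ol
Conditions: NaBH4, MeOH, 0 °C; aq NH4Cl quench
Reagents that add atoms: none
Why: Borohydride reduction of the ketone to the racemic bromohydrin, with low temperature and a mildly acidic quench preventing epoxide closure; the racemate suffices because this stereocentre is erased in step 5.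

Step 4
Reactants: 4 2-hydroxy-3,4,6-trimethoxybenzaldehyde; 6 rac-2-bromo-1-(3,4-dimethoxyphenyl)ethan-1-ol
Product: 7 rac-2-[2-bromo-1-(3,4-dimethoxyphenyl)ethoxy]-3,4,6-trimethoxybenzaldehyde
Conditions: PPh3, DIAD, THF, 0 °C → rt
Reagents that add atoms: none
Why: Mitsunobu etherification of the acidic, hydrogen-bonded phenol with the secondary benzylic alcohol, in which the aldehyde and the primary bromide are inert and the configuration of the product is irrelevant.

Step 5
Reactants: 7 rac-2-[2-bromo-1-(3,4-dimethoxyphenyl)ethoxy]-3,4,6-trimethoxybenzaldehyde
Product: 8 2-{[1-(3,4-dimethoxyphenyl)ethenyl]oxy}-3,4,6-trimethoxybenzaldehyde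
Conditions: KOtBu (1.2 equiv), THF, 0 °C → rt; aq NaHCO3 work-up, Et3N-deactivated silica
Reagents that add atoms: none
Why: E2 dehydrobromination of a 2-bromoethyl aryl ether to an aryl vinyl ether, in which the only β-hydrogen is the benzylic, oxygen-bearing C–H so that only the 1,1-disubstituted enol ether can form, and the non-enolisable, electron-rich aldehyde should tolerate tert-butoxide at low temperature.

Step 6
Reactants: 8 2-{[1-(3,4-dimethoxyphenyl)ethenyl]oxy}-3,4,6-trimethoxybenzaldehyde
Product: 9 (2S)-2-(3,4-dimethoxyphenyl)-5,7,8-trimethoxy-2,3-dihydro-4H-1-benzopyran-4-one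
Conditions: [Rh(cod)Cl]2 (2.5 mol%), DTBM-SEGPHOS (5.5 mol%, the enantiomer that delivers 9), sodium tetrakis[3,5-bis(trifluoromethyl)phenyl]borate (5 mol%), dry degassed 1,4-dioxane, 80 °C
Reagents that add atoms: none
Why: Proposed new method: cationic monovalent rhodium should insert into the aldehyde C–H bond to give an acyl hydride of trivalent rhodium, the enol ether double bond should then insert into Rh–H with hydride going to C2 and rhodium to the terminal CH2, and C–C reductive elimination from the seven-membered acyl alkyl rhodacycle should form the C3–C4 bond and release the catalyst. The closest known reaction type is the rhodium/chiral bisphosphine-catalysed enantioselective intramolecular endo-hydroacylation of 1,1-disubstituted alkenes in ortho-allylbenzaldehydes (to 3-substituted tetralones) and in 2-(1-substituted vinyl)benzaldehydes (to 3-substituted indanones); the new element is the oxygen atom in the tether, which makes the alkene an aryl enol ether. Ring C closes in a 6-endo-trig mode with respect to the alkene. The C2 stereocentre is set under catalyst control in the hydride transfer, where the C2-symmetric bisphosphine distinguishes the two enantiotopic faces of the alkene (aryl against aryloxy substituent). The step needs endo closure over 5-exo closure to a 2-methyl-2-arylbenzofuran-3-one, and insertion over decarbonylation and over β-aryloxide elimination: the 1,1-disubstitution directs rhodium to the unhindered terminal carbon, the flanking 2-vinyloxy and 6-methoxy oxygens can chelate and stabilise the acyl hydride while the short ortho tether holds the alkene next to it, and the rhodacycle keeps Rh–C3 and C2–O1 away from the syn-coplanar geometry that β-elimination requires. The neutral, base-free conditions should also protect the flavanone from racemisation by retro-oxa-Michael ring opening.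

**Compound list**

1 | 1,2,3,5-tetramethoxybenzene | COc1cc(OC)c(OC)c(OC)c1 | starting material
2 | N-methyl-N-[(2,3,4,6-tetramethoxyphenyl)methylidene]methanaminium chloride (aryl iminium chloride) | COc1cc(OC)c(C=[N+](C)C)c(OC)c1OC.[Cl-] | intermediate
3 | 2,3,4,6-tetramethoxybenzaldehyde | COc1cc(OC)c(C=O)c(OC)c1OC | intermediate
4 | 2-hydroxy-3,4,6-trimethoxybenzaldehyde | COc1cc(OC)c(C=O)c(O)c1OC | intermediate
5 | 2-bromo-1-(3,4-dimethoxyphenyl)ethan-1-one | COc1ccc(C(=O)CBr)cc1OC | starting material
6 | rac-2-bromo-1-(3,4-dimethoxyphenyl)ethan-1-ol | COc1ccc(C(O)CBr)cc1OC | intermediate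
7 | rac-2-[2-bromo-1-(3,4-dimethoxyphenyl)ethoxy]-3,4,6-trimethoxybenzaldehyde | COc1ccc(C(CBr)Oc2c(C=O)c(OC)cc(OC)c2OC)cc1OC | intermediate
8 | 2-{[1-(3,4-dimethoxyphenyl)ethenyl]oxy}-3,4,6-trimethoxybenzaldehyde | COc1ccc(C(=C)Oc2c(C=O)c(OC)cc(OC)c2OC)cc1OC | intermediate
9 | (2S)-2-(3,4-dimethoxyphenyl)-5,7,8-trimethoxy-2,3-dihydro-4H-1-benzopyran-4-one | COc1ccc([C@@H]2CC(=O)c3c(OC)cc(OC)c(OC)c3O2)cc1OC | target

**Step count and risks**

Total step count: 6. Longest linear sequence: 5 steps (steps 1, 2, 4, 5 and 6).

Steps most likely to fail:

1. Step 6 (proposed new method). The oxygen-tethered enol ether may fail to insert productively: the acyl hydride may decarbonylate, the alkyl rhodium species may lose the aryloxy group by β-elimination, closure may go 5-exo, or face discrimination may be poor. The fallback uses known chemistry, sets the stereocentre before the ring closure and still closes ring C through the C3–C4 bond; it sets out from 5 and 4 and comes back at 9. Ketone 5 is reduced with catalytic (S)-2-methyl-CBS-oxazaborolidine and BH3·SMe2 in THF at 0 °C (Corey–Bakshi–Shibata reduction, aryl as the large group) to (1S)-2-bromo-1-(3,4-dimethoxyphenyl)ethan-1-ol F1. Mitsunobu etherification of 4 with F1 (PPh3, DIAD, THF, −20 °C), with inversion, should give 2-[(1R)-2-bromo-1-(3,4-dimethoxyphenyl)ethoxy]-3,4,6-trimethoxybenzaldehyde F2. An N-heterocyclic carbene generated from 3-benzyl-5-(2-hydroxyethyl)-4-methylthiazolium chloride and DBU in dioxane at 80 °C should turn the aldehyde into its Breslow intermediate, which displaces the primary bromide intramolecularly (the known carbene-catalysed cyclisation of 2-(2-haloethoxy)benzaldehydes to chroman-4-ones). This gives 9 with C2 untouched; the descriptor changes from R to S only because CH2Br outranks aryl and CH2C(=O) does not. Low temperature in the Mitsunobu step and short exposure to DBU are meant to limit ionisation and base-induced racemisation.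

2. Step 4. The doubly ortho-substituted, hydrogen-bonded phenol may be a sluggish Mitsunobu partner, and the electron-rich benzylic oxyphosphonium ion may ionise and eliminate instead of being substituted. The fallback sets out from 6 and 4 and comes back at 7. Alcohol 6 is converted with PBr3 in CH2Cl2 at 0 °C into 4-(1,2-dibromoethyl)-1,2-dimethoxybenzene F3, used crude; phenol 4 is then O-alkylated at the activated benzylic position of F3 with K2CO3 in acetone at rt (Williamson etherification with a benzylic bromide).

3. Step 5. tert-Butoxide may attack the aldehyde, the elimination may stay incomplete, or the acid-labile enol ether may hydrolyse during isolation. The fallback sets out from 7 and comes back at 8 under near-neutral conditions. Bromide 7 is displaced with sodium benzeneselenolate (from PhSeSePh and a deficit of NaBH4 in EtOH/THF at 0 °C, so that no hydride remains to reduce the aldehyde) to give rac-2-[1-(3,4-dimethoxyphenyl)-2-(phenylselanyl)ethoxy]-3,4,6-trimethoxybenzaldehyde F4. Oxidation with NaIO4 (NaHCO3, MeOH/THF/H2O, 0 °C) gives the selenoxide rac-2-[1-(3,4-dimethoxyphenyl)-2-(phenylseleninyl)ethoxy]-3,4,6-trimethoxybenzaldehyde F5, which on warming to 60 °C with iPr2NH should undergo syn-elimination toward its only β-hydrogen (the known route from 2-(phenylselanyl)ethyl ethers to vinyl ethers).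

**Further compounds**

F1 | step 6 | (1S)-2-bromo-1-(3,4-dimethoxyphenyl)ethan-1-ol | COc1ccc([C@@H](CBr)O)cc1OC
F2 | step 6 | 2-[(1R)-2-bromo-1-(3,4-dimethoxyphenyl)ethoxy]-3,4,6-trimethoxybenzaldehyde | COc1ccc([C@H](CBr)Oc2c(C=O)c(OC)cc(OC)c2OC)cc1OC
F3 | step 4 | 4-(1,2-dibromoethyl)-1,2-dimethoxybenzene | COc1ccc(C(Br)CBr)cc1OC
F4 | step 5 | rac-2-[1-(3,4-dimethoxyphenyl)-2-(phenylselanyl)ethoxy]-3,4,6-trimethoxybenzaldehyde | COc1ccc(C(C[Se]c2ccccc2)Oc2c(C=O)c(OC)cc(OC)c2OC)cc1OC
F5 | step 5 | rac-2-[1-(3,4-dimethoxyphenyl)-2-(phenylseleninyl)ethoxy]-3,4,6-trimethoxybenzaldehyde | COc1ccc(C(C[Se](=O)c2ccccc2)Oc2c(C=O)c(OC)cc(OC)c2OC)cc1OC
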